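## Retrosynthetic overview

1. The target is cut back to its 6-desmethyl enone; the C6 methyl is added last by kinetic enolate methylation anti to the C5 side chain and the C4 oxygen.
2. The cyclohexenone is formed by aldol cyclodehydration across C2–C3. Its ring atoms C3–C4–C5–C6–C1–C2 are sugar carbons C1–C6 of the cellulose-derived ketone Cyrene; O6 becomes the 2-OMe oxygen and O5 the C1 carbonyl oxygen.
3. The acyclic 6-O-methyl-hexos-5-ulose comes from dithioacetal opening of the 1,6-anhydro ketal, O6 methylation and O5 oxidation.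
4. C5 is set by exo-face farnesylation of the Cyrene enolate; C4 is set by exo hydride delivery followed by Mitsunobu inversion on the rigid bicycle.
5. Ring order: both rings of Cyrene are opened in step 4; the only ring of the target is closed in step 7.

Key step: step 7

Remarks: the target SMILES is read as (4R,5R,6R), with 4-OH/5-side chain cis and 5-side chain/6-Me trans. Cyrene and (2E,6E)-farnesyl bromide are taken as commercial. "Farnesyl" means (2E,6E)-3,7,11-trimethyldodeca-2,6,10-trien-1-yl. Bicyclic and acyclic intermediates use sugar numbering (C1–C6, O5, O6) in the Why lines; carbocycles use target numbering.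

## Route

Step 1
Reactants: 1 Cyrene [(1S,5R)-6,8-dioxabicyclo[3.2.1]octan-4-one]; 2 (2E,6E)-farnesyl bromide
Product: 4 (1S,3R,5R)-3-farnesyl-6,8-dioxabicyclo[3.2.1]octan-4-one, via lithium enolate 3 (not isolated)
Conditions: LDA (1.05 equiv), THF, −78 °C (ketone added to base); then 2, DMPU, −78 → −20 °C
Reagents that add atoms: none
Why: Lithium enolate alkylation, in which C3 is the only enolisable position of Cyrene (the other α-carbon is the bridgehead acetal carbon) and the allylic bromide should enter on the exo face anti to the 1,6-anhydro bridge, which is also the equatorial, thermodynamically preferred position of this epimerisable centre (3R, the later C5).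

Step 2
Reactants: 4 (1S,3R,5R)-3-farnesyl-6,8-dioxabicyclo[3.2.1]octan-4-one
Product: 5 (1S,3R,4S,5R)-3-farnesyl-6,8-dioxabicyclo[3.2.1]octan-4-ol
Conditions: NaBH4, MeOH, −20 → 0 °C
Reagents that add atoms: none
Why: Borohydride reduction, in which hydride should add to the exo face, anti to the bridge and antiperiplanar to the axial anomeric C–O bond (Felkin–Anh), the facial preference known for Cyrene and levoglucosenone, to give the equatorial 4S alcohol.

Step 3
Reactants: 5 (1S,3R,4S,5R)-3-farnesyl-6,8-dioxabicyclo[3.2.1]octan-4-ol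
Product: 6 (1S,3R,4R,5R)-3-farnesyl-6,8-dioxabicyclo[3.2.1]octan-4-yl benzoate
Conditions: PPh3, DIAD, PhCO2H, toluene, 0 → 50 °C
Reagents that add atoms: benzoic acid, OC(=O)c1ccccc1
Why: Mitsunobu reaction, in which benzoate displaces the equatorial oxyphosphonium by SN2 along the open axial exo trajectory (the inversion mode known for C2 sulfonates of 1,6-anhydrohexopyranoses), which sets the later C4 with oxygen cis to the farnesyl group and installs the ester protecting group, while E2 is disfavoured because no hydrogen is antiperiplanar to the leaving group.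

Step 4
Reactants: 6 (1S,3R,4R,5R)-3-farnesyl-6,8-dioxabicyclo[3.2.1]octan-4-yl benzoate
Product: 7 (1R,2R,4S)-1-(1,3-dithian-2-yl)-2-farnesyl-4,5-dihydroxypentyl benzoate
Conditions: HS(CH2)3SH (3 equiv), BF3·OEt2, CH2Cl2, −20 → 0 °C, argon, dark
Reagents that add atoms: propane-1,3-dithiol, SCCCS
Why: Lewis-acid dithioacetalisation of a 1,6-anhydro sugar, in which both acetal C–O bonds are exchanged for C–S bonds, so that the pyranose and dioxolane rings open, sugar C1 is masked as a dithiane and O5–H and O6–H are freed without touching a stereocentre.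

Step 5
Reactants: 7 (1R,2R,4S)-1-(1,3-dithian-2-yl)-2-farnesyl-4,5-dihydroxypentyl benzoate
Product: 9 (1R,2R,4S)-1-(1,3-dithian-2-yl)-2-farnesyl-4-hydroxy-5-methoxypentyl benzoate, via stannylene acetal 8 (not isolated)
Conditions: Bu2SnO, toluene, reflux (Dean–Stark); then MeI, CsF, DMF, rt
Reagents that add atoms: iodomethane, CI
Why: Stannylene-acetal-directed mono-O-alkylation, in which the dibutylstannylene of the terminal 1,2-diol is alkylated at the primary oxygen under fluoride activation, so that the methyl group should end up on O6 (the later 2-OMe) only.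

Step 6
Reactants: 9 (1R,2R,4S)-1-(1,3-dithian-2-yl)-2-farnesyl-4-hydroxy-5-methoxypentyl benzoate
Product: 10 (1R,2R)-1-(1,3-dithian-2-yl)-2-farnesyl-5-methoxy-4-oxopentyl benzoate
Conditions: SO3·pyridine, DMSO, iPr2NEt, CH2Cl2, 0 °C
Reagents that add atoms: none
Why: Parikh–Doering oxidation of the only free hydroxyl gives the methoxymethyl ketone (the later C1=O) under activated-DMSO conditions that are compatible with the dithiane, the benzoate and the trisubstituted alkenes.

Step 7
Reactants: 10 (1R,2R)-1-(1,3-dithian-2-yl)-2-farnesyl-5-methoxy-4-oxopentyl benzoate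
Product: 13 (1R,6R)-6-farnesyl-3-methoxy-4-oxocyclohex-2-en-1-yl benzoate, via keto-aldehyde 11 (not isolated), via cyclic ketol 12 (not isolated)
Conditions: MeI (excess), CaCO3, MeCN–H2O 9:1, 40 °C; extractive work-up; then L-proline (30 mol %), DMSO, rt → 45 °C
Reagents that add atoms: none
Why: S-Methylation and hydrolysis release the aldehyde of 11 (the later C3) under neutral conditions; proline then forms an enamine of the methoxymethyl ketone at the oxygen-bearing α-carbon (the regiochemistry known for hydroxy- and methoxyacetone donors), this adds to the aldehyde, and ketol 12 loses water by E1cB to the conjugated 2-methoxy enone. The closest known reaction types are the amine-catalysed Hajos–Parrish/Robinson-type aldol cyclodehydration of 1,5-dicarbonyls and the Ferrier carbocyclisation of hexose-derived keto-aldehydes, whose carbon mapping (sugar C6 attacks sugar C1) is reproduced here without mercury. The cyclohexenone is closed in the 6-(enolendo)-exo-trig mode by forming C2–C3, and this is the only possible aldol because every other donor–acceptor pairing would give a four-membered ring. No stereocentre is created permanently, since C2 and C3 of 12 become sp2, while C4 and C5 are carried over unchanged from sugar C2 and C3. The selectivity that is needed is ketone-enamine formation in preference to enolisation of the α-benzoyloxy aldehyde, whose α-carbon is the later C4. It should be secured by the neutral unmasking, the absence of strong base and the slow enamine formation of α-branched aldehydes with proline.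

Step 8
Reactants: 13 (1R,6R)-6-farnesyl-3-methoxy-4-oxocyclohex-2-en-1-yl benzoate
Product: 14 (4R,5R)-5-farnesyl-4-hydroxy-2-methoxycyclohex-2-en-1-one
Conditions: K2CO3 (0.2 equiv), MeOH, 0 °C
Reagents that add atoms: none
Why: Carbonate-catalysed transesterification (Zemplén-type) removes the benzoate as methyl benzoate, and because C5–H is not acidic and C4–H only vinylogously so, both stereocentres should survive the brief cold treatment.

Step 9
Reactants: 14 (4R,5R)-5-farnesyl-4-hydroxy-2-methoxycyclohex-2-en-1-one
Product: 16 (4R,5R,6R)-5-farnesyl-4-hydroxy-2-methoxy-6-methylcyclohex-2-en-1-one, via dilithio dianion 15 (not isolated)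
Conditions: LDA (2.2 equiv), THF, −78 °C; MeI (1.5 equiv), −78 → −40 °C; AcOH quench at −78 °C
Reagents that add atoms: iodomethane, CI
Why: α′-Alkylation of an alkoxide–enolate dianion (C-alkylation in the presence of a lithium alkoxide, as in Frater–Seebach chemistry), in which MeI should approach C6 anti to the C5 side chain and the C4–OLi group, which lie on the same face, to give the 5,6-trans methyl (6R), which is also expected to be the thermodynamically favoured epimer.

## Compound list

1 | Cyrene, (1S,5R)-6,8-dioxabicyclo[3.2.1]octan-4-one | O=C1CC[C@H]2CO[C@@H]1O2 | starting material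
2 | (2E,6E)-farnesyl bromide | BrC/C=C(\C)CC/C=C(\C)CCC=C(C)C | starting material
3 | lithium enolate of Cyrene (C2=C3 enolate) | [Li]OC1=CC[C@H]2CO[C@@H]1O2 | intermediate
4 | (1S,3R,5R)-3-farnesyl-6,8-dioxabicyclo[3.2.1]octan-4-one (farnesyl exo, anti to the bridge) | O=C1[C@H](C/C=C(\C)CC/C=C(\C)CCC=C(C)C)C[C@H]2CO[C@@H]1O2 | intermediate
5 | (1S,3R,4S,5R)-3-farnesyl-6,8-dioxabicyclo[3.2.1]octan-4-ol (OH syn to the bridge, trans to farnesyl) | O[C@H]1[C@H](C/C=C(\C)CC/C=C(\C)CCC=C(C)C)C[C@H]2CO[C@@H]1O2 | intermediate
6 | (1S,3R,4R,5R)-3-farnesyl-6,8-dioxabicyclo[3.2.1]octan-4-yl benzoate (OBz anti to the bridge, cis to farnesyl) | O=C(O[C@@H]1[C@H](C/C=C(\C)CC/C=C(\C)CCC=C(C)C)C[C@H]2CO[C@@H]1O2)c1ccccc1 | intermediate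
7 | (1R,2R,4S)-1-(1,3-dithian-2-yl)-2-farnesyl-4,5-dihydroxypentyl benzoate | OC[C@@H](O)C[C@@H](C/C=C(\C)CC/C=C(\C)CCC=C(C)C)[C@@H](OC(=O)c1ccccc1)C1SCCCS1 | intermediate
8 | 2,2-dibutyl-1,3,2-dioxastannolane (stannylene acetal) of the 4,5-diol of 7 | CCCC[Sn]1(CCCC)OC[C@H](C[C@@H](C/C=C(\C)CC/C=C(\C)CCC=C(C)C)[C@@H](OC(=O)c2ccccc2)C2SCCCS2)O1 | intermediate
9 | (1R,2R,4S)-1-(1,3-dithian-2-yl)-2-farnesyl-4-hydroxy-5-methoxypentyl benzoate | COC[C@@H](O)C[C@@H](C/C=C(\C)CC/C=C(\C)CCC=C(C)C)[C@@H](OC(=O)c1ccccc1)C1SCCCS1 | intermediate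
10 | (1R,2R)-1-(1,3-dithian-2-yl)-2-farnesyl-5-methoxy-4-oxopentyl benzoate | COCC(=O)C[C@@H](C/C=C(\C)CC/C=C(\C)CCC=C(C)C)[C@@H](OC(=O)c1ccccc1)C1SCCCS1 | intermediate
11 | (2R,3R)-3-farnesyl-6-methoxy-1,5-dioxohexan-2-yl benzoate (keto-aldehyde) | COCC(=O)C[C@@H](C/C=C(\C)CC/C=C(\C)CCC=C(C)C)[C@@H](OC(=O)c1ccccc1)C=O | intermediate
12 | (1R,6R)-6-farnesyl-2-hydroxy-3-methoxy-4-oxocyclohexyl benzoate (ketol; C2 and C3 of the ring undefined) | COC1C(O)[C@H](OC(=O)c2ccccc2)[C@H](C/C=C(\C)CC/C=C(\C)CCC=C(C)C)CC1=O | intermediate
13 | (1R,6R)-6-farnesyl-3-methoxy-4-oxocyclohex-2-en-1-yl benzoate | COC1=C[C@H](OC(=O)c2ccccc2)[C@H](C/C=C(\C)CC/C=C(\C)CCC=C(C)C)CC1=O | intermediate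
14 | (4R,5R)-5-farnesyl-4-hydroxy-2-methoxycyclohex-2-en-1-one | COC1=C[C@H](O)[C@H](C/C=C(\C)CC/C=C(\C)CCC=C(C)C)CC1=O | intermediate
15 | dilithio alkoxide–dienolate of 14 (O4–Li and C1(OLi)=C6) | COC1=C[C@H](O[Li])[C@H](C/C=C(\C)CC/C=C(\C)CCC=C(C)C)C=C1O[Li] | intermediate
16 | (4R,5R,6R)-4-hydroxy-2-methoxy-6-methyl-5-[(2E,6E)-3,7,11-trimethyldodeca-2,6,10-trien-1-yl]cyclohex-2-en-1-one | COC1=C[C@H](O)[C@H](C/C=C(\C)CC/C=C(\C)CCC=C(C)C)[C@@H](C)C1=O | target

## Step count and risks

Total step count: 9. Longest linear sequence: 9 steps (from Cyrene).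

Steps most likely to fail:

1. Step 7 (key step). What may go wrong: loss of configuration at the aldehyde α-carbon (the later C4) by enolisation or enamine formation before the ring closes, or stalling at the ketol stage. Fallback: setting out from ketone 10, soft enolisation with TBSOTf/Et3N toward the methoxy-bearing carbon should give the (Z)-tert-butyldimethylsilyl enol ether F1. Dimethyl(methylthio)sulfonium tetrafluoroborate (DMTSF) then turns the dithiane into a thionium ion, which the enol silane captures in a Mukaiyama-type six-ring closure to give the 2-{[3-(methyldisulfanyl)propyl]sulfanyl} ketone F2. DBU-induced E1cB loss of the thiolate comes back to the route at enone benzoate 13. The aldehyde is never free on this path, so the centre next to it cannot epimerise.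

2. Step 3. What may go wrong: slow SN2 at the C2 centre flanked by the acetal carbon and the branched C3, so that the oxyphosphonium is consumed by side reactions instead of inversion. Fallback: setting out from alcohol 5, Tf2O/pyridine gives the equatorial triflate F3, which is displaced with inversion by tetrabutylammonium benzoate in toluene (the reaction mode of 1,6-anhydrohexopyranose 2-triflates). This comes back to the route at benzoate 6.

3. Step 5. What may go wrong: competing S-methylation of the dithiane by MeI and incomplete discrimination between the primary and the secondary hydroxyl. Fallback: setting out from benzoate 6 and bypassing diol 7, acid-catalysed methanolysis of the 1,6-anhydro bridge (MeOH, cat. TMSOTf, CH2Cl2) gives the methyl pyranoside with a free primary hydroxyl F4 (anomeric mixture). Methylation with MeOTf and 2,6-di-tert-butyl-4-methylpyridine, at a stage with no sulfur and no second hydroxyl, gives the 6-O-methyl pyranoside F5. Propane-1,3-dithiol/BF3·OEt2 then opens the glycoside to the acyclic dithiane with only O5–H free, which comes back to the route at compound 9.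

Further compounds
F1 | step 7 | (Z)-tert-butyldimethylsilyl enol ether of ketone 10 (enol C=C toward the methoxy-bearing carbon) | CO/C=C(O[Si](C)(C)C(C)(C)C)/C[C@@H](C/C=C(\C)CC/C=C(\C)CCC=C(C)C)[C@@H](OC(=O)c1ccccc1)C1SCCCS1
F2 | step 7 | (1R,6R)-6-farnesyl-3-methoxy-2-{[3-(methyldisulfanyl)propyl]sulfanyl}-4-oxocyclohexyl benzoate (C2 and C3 undefined) | COC1C(SCCCSSC)[C@H](OC(=O)c2ccccc2)[C@H](C/C=C(\C)CC/C=C(\C)CCC=C(C)C)CC1=O
F3 | step 3 | (1S,3R,4S,5R)-3-farnesyl-6,8-dioxabicyclo[3.2.1]octan-4-yl trifluoromethanesulfonate | FC(F)(F)S(=O)(=O)O[C@H]1[C@H](C/C=C(\C)CC/C=C(\C)CCC=C(C)C)C[C@H]2CO[C@@H]1O2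
F4 | step 5 | methyl 2-O-benzoyl-3,4-dideoxy-3-C-farnesyl-hexopyranoside with free 6-OH (2R,3R,5S; anomeric mixture) | COC1O[C@H](CO)C[C@@H](C/C=C(\C)CC/C=C(\C)CCC=C(C)C)[C@H]1OC(=O)c1ccccc1
F5 | step 5 | methyl 2-O-benzoyl-3,4-dideoxy-3-C-farnesyl-6-O-methyl-hexopyranoside (2R,3R,5S; anomeric mixture) | COC1O[C@H](COC)C[C@@H](C/C=C(\C)CC/C=C(\C)CCC=C(C)C)[C@H]1OC(=O)c1ccccc1
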